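Everything rests on the bond between the CH one-carbon bridge of the bicyclo[3.1.1]heptenone (a cyclobutane carbon) and the gem-dimethyl quaternary carbon; forming it closes the seven-membered ring that spans the 1,3-positions of the cyclobutane. The CH is carried as the carbonyl carbon of a bicyclo[3.1.1]heptan-6-one (intramolecular ketene–alkene [2+2]), the quaternary carbon as an isopropenyl group on the side chain of the opposite cyclobutane carbon. In one operation the ketone is condensed to its tosylhydrazone, iron-hydride hydrogen-atom transfer makes the tertiary radical, 7-exo closure onto C=N follows, and loss of sulfinate and N2 leaves the C–H: a traceless reductive ring-closing alkylation that exploits the 1,3-diaxial relationship across the cyclobutane.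

Key step: step 12

Remark (locants used below): C1 methacrylate carbinol, C2 methylene, C3 isobutyrate carbinol, C4 methylated cyclobutane carbon, C5 cyclobutane CH next to the ketone C6, C7 and C8 the enone carbons (C8 bears the methyl), C9 cyclobutane CH next to C8, C10 cyclobutane CH bonded to C11, C11 gem-dimethyl carbon.

Remark (assumption): for the three reagent-controlled steps (1, 7, 9) the required facial selectivity is stated; the named antipode of each chiral reagent is the one expected to deliver it, and the other antipode would be used if the sense were opposite. C8 is a sacrificial stereocenter that is erased in step 14.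

Step 1
Reactants: 1 (2E)-3-methyl-4-oxobut-2-en-1-yl acetate; 2 3-methylbut-3-en-2-one
Product: 3 (2E,4R)-4-hydroxy-3,7-dimethyl-6-oxoocta-2,7-dien-1-yl acetate
Conditions: 2, (−)-B-chlorodiisopinocampheylborane [(−)-Ipc2BCl], Et3N, Et2O, 0 °C; then 1, −78 → −20 °C; H2O2, MeOH, pH 7 buffer, 0 °C
Reagents that add atoms: none
Why: Diisopinocampheylboron-mediated aldol reaction of a methyl ketone, in which the ketone can enolise only at CH3 and the isopinocampheyl ligands should direct the enolborinate to the Re face of the enal to set the (R)-carbinol C3.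

Step 2
Reactants: 3 (2E,4R)-4-hydroxy-3,7-dimethyl-6-oxoocta-2,7-dien-1-yl acetate
Product: 4 (2E,4R,6R)-1-acetoxy-6-hydroxy-3,7-dimethylocta-2,7-dien-4-yl 2-methylpropanoate
Conditions: isobutyraldehyde (5 equiv), SmI2 (0.2 equiv, premixed with the aldehyde), THF, −10 °C
Reagents that add atoms: isobutyraldehyde, CC(C)C=O
Why: Evans–Tishchenko reduction, in which the samarium-bound hemiacetal formed from the C3 hydroxyl and isobutyraldehyde delivers hydride intramolecularly to the C1 ketone through a six-membered chair, which should set C1 anti to C3 (1R) and leave the isobutyrate on O3 and a free hydroxyl on C1.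

Step 3
Reactants: 4 (2E,4R,6R)-1-acetoxy-6-hydroxy-3,7-dimethylocta-2,7-dien-4-yl 2-methylpropanoate
Product: 5 (2E,4R,6R)-1-acetoxy-6-[tert-butyl(dimethyl)silyl]oxy-3,7-dimethylocta-2,7-dien-4-yl 2-methylpropanoate
Conditions: TBSOTf, 2,6-lutidine, CH2Cl2, −78 °C
Reagents that add atoms: tert-butyldimethylsilyl triflate, CC(C)(C)[Si](C)(C)OS(=O)(=O)C(F)(F)F
Why: Silylation of the only free hydroxyl with a silyl triflate and a hindered base should proceed at low temperature without 1,3-acyl migration.

Step 4
Reactants: 5 (2E,4R,6R)-1-acetoxy-6-[tert-butyl(dimethyl)silyl]oxy-3,7-dimethylocta-2,7-dien-4-yl 2-methylpropanoate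
Product: 6 (2E,4R,6R)-6-[tert-butyl(dimethyl)silyl]oxy-1-hydroxy-3,7-dimethylocta-2,7-dien-4-yl 2-methylpropanoate
Conditions: K2CO3 (0.2 equiv), MeOH, 0 °C
Reagents that add atoms: none
Why: Base-catalysed transesterification, in which the primary acetate should be methanolysed much faster than the α-branched isobutyrate of the hindered secondary alcohol.

Step 5
Reactants: 6 (2E,4R,6R)-6-[tert-butyl(dimethyl)silyl]oxy-1-hydroxy-3,7-dimethylocta-2,7-dien-4-yl 2-methylpropanoate
Product: 7 (2E,4R,6R)-6-[tert-butyl(dimethyl)silyl]oxy-3,7-dimethyl-1-oxoocta-2,7-dien-4-yl 2-methylpropanoate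
Conditions: MnO2, CH2Cl2, 23 °C
Reagents that add atoms: none
Why: Allylic alcohol oxidation with MnO2 under neutral conditions should give the enal with retention of the E geometry and of the silyl ether.

Step 6
Reactants: 8 methyl 3-methylbut-2-enoate
Product: 9 tert-butyl[(1-methoxy-3-methylbuta-1,3-dien-1-yl)oxy]dimethylsilane
Conditions: LiN(i-Pr)2, THF, −78 °C; then TBSCl, DMPU, −78 → 0 °C
Reagents that add atoms: tert-butyldimethylsilyl chloride, CC(C)(C)[Si](C)(C)Cl
Why: γ-Deprotonation of the senecioate ester and O-silylation of the extended enolate give the silyl dienol ether that serves as the vinylogous nucleophile.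

Step 7
Reactants: 7 (2E,4R,6R)-6-[tert-butyl(dimethyl)silyl]oxy-3,7-dimethyl-1-oxoocta-2,7-dien-4-yl 2-methylpropanoate; 9 tert-butyl[(1-methoxy-3-methylbuta-1,3-dien-1-yl)oxy]dimethylsilane
Product: 10 methyl (2E,5S,6E,8R,10R)-10-[tert-butyl(dimethyl)silyl]oxy-5-hydroxy-3,7,11-trimethyl-8-(2-methylpropanoyloxy)dodeca-2,6,11-trienoate
Conditions: SiCl4 (1.1 equiv), (S,S)-bisphosphoramide catalyst [N,N'-dimethylpentane-1,5-diamine capped on both nitrogens with the P(=O) diamide of (S)-N,N'-dimethyl-1,1'-binaphthyl-2,2'-diamine] (5 mol %), i-Pr2NEt (10 mol %), CH2Cl2, −78 °C; aq. NaHCO3/KF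
Reagents that add atoms: none
Why: Catalytic enantioselective vinylogous Mukaiyama aldol reaction, in which the phosphoramide-bound trichlorosilyl cation activates the enal, the dienol ether attacks through its γ-carbon to give the E enoate, and the catalyst antipode chosen for Si-face addition should set the (S)-carbinol C6 independently of the remote C3 center.

Step 8
Reactants: 10 methyl (2E,5S,6E,8R,10R)-10-[tert-butyl(dimethyl)silyl]oxy-5-hydroxy-3,7,11-trimethyl-8-(2-methylpropanoyloxy)dodeca-2,6,11-trienoate
Product: 11 methyl (2E,5S,6E,8R,10R)-10-[tert-butyl(dimethyl)silyl]oxy-3,7,11-trimethyl-8-(2-methylpropanoyloxy)-5-(triethylsilyloxy)dodeca-2,6,11-trienoate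
Conditions: TESCl, imidazole, DMF, 0 °C
Reagents that add atoms: chlorotriethylsilane, CC[Si](Cl)(CC)CC
Why: Silylation of the secondary allylic alcohol with the more labile triethylsilyl group, chosen so that it can later be removed in the presence of the TBS ether.

Step 9
Reactants: 11 methyl (2E,5S,6E,8R,10R)-10-[tert-butyl(dimethyl)silyl]oxy-3,7,11-trimethyl-8-(2-methylpropanoyloxy)-5-(triethylsilyloxy)dodeca-2,6,11-trienoate
Product: 12 methyl (3R,5S,6E,8R,10R)-10-[tert-butyl(dimethyl)silyl]oxy-3,7,11-trimethyl-8-(2-methylpropanoyloxy)-5-(triethylsilyloxy)dodeca-6,11-dienoate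
Conditions: Cu(OAc)2·H2O (5 mol %), (S)-p-Tol-BINAP (5 mol %), (EtO)2MeSiH, t-BuOH, toluene, 0 → 23 °C
Reagents that add atoms: none
Why: Ligated copper hydride asymmetric conjugate reduction, in which hydride is delivered to the β-carbon C8 of the enoate on the face selected by the ligand (3R in the ester numbering) while the isolated alkenes and the other esters are not reduced.

Step 10
Reactants: 12 methyl (3R,5S,6E,8R,10R)-10-[tert-butyl(dimethyl)silyl]oxy-3,7,11-trimethyl-8-(2-methylpropanoyloxy)-5-(triethylsilyloxy)dodeca-6,11-dienoate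
Product: 13 (3R,5S,6E,8R,10R)-10-[tert-butyl(dimethyl)silyl]oxy-3,7,11-trimethyl-8-(2-methylpropanoyloxy)-5-(triethylsilyloxy)dodeca-6,11-dienoic acid
Conditions: LiOH·H2O (1.5 equiv), THF/MeOH/H2O, 0 °C; then aq. HCl to pH 4, 0 °C
Reagents that add atoms: lithium hydroxide, [Li+].[OH-]
Why: Saponification, in which the unhindered, no longer conjugated methyl ester should be hydrolysed selectively in the presence of the α-branched secondary isobutyrate.

Step 11
Reactants: 13 (3R,5S,6E,8R,10R)-10-[tert-butyl(dimethyl)silyl]oxy-3,7,11-trimethyl-8-(2-methylpropanoyloxy)-5-(triethylsilyloxy)dodeca-6,11-dienoic acid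
Product: 16 bicyclo[3.1.1]heptan-6-one with the side chain on C4 anti to the C6–C8 bridge, via acid chloride 14 (not isolated), via alkylketene 15 (not isolated)
Conditions: 1-chloro-N,N,2-trimethylprop-1-en-1-amine, CH2Cl2, 0 °C; then slow addition to Et3N, toluene, 110 °C (high dilution)
Reagents that add atoms: none
Why: Intramolecular ketene–alkene [2+2] cycloaddition in the crossed mode, in which the ketene carbonyl carbon C10 bonds to the less substituted alkene carbon C5 and the α-carbon C9 to C4, suprafacial addition to the E alkene puts the C4 methyl syn and the side chain anti to the three-carbon bridge, and A(1,3) strain between the C6 substituents and the cis methyl on C4 holds the C6 hydrogen in the alkene plane so that the tether delivers the ketene to one face only, which should set C4, C5 and C9 as in the target.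

Step 12
Reactants: 16 bicyclo[3.1.1]heptan-6-one with the side chain on C4 anti to the C6–C8 bridge
Product: 19 tricyclic bis-silyl ether with the C10–C11 bond, via tosylhydrazone 17 (not isolated), via sulfonylhydrazide 18 (not isolated)
Conditions: TsNHNH2, EtOH, 50 °C; then Fe(acac)3 (0.5 equiv), PhSiH3, EtOH, 60 °C (0.01 M); then NaOAc, 80 °C
Reagents that add atoms: none
Why: Condensation gives the tosylhydrazone, the iron hydride formed from Fe(acac)3 and PhSiH3 transfers a hydrogen atom to the CH2 terminus of the isopropenyl group, and the nucleophilic tertiary radical at C11 adds to the hydrazone carbon C10; the hydrazinyl radical is reduced and protonated, and base-induced loss of p-toluenesulfinate gives an alkyl diazene that expels N2 and leaves hydrogen on C10. The closest known reaction types are the iron-hydride reductive alkylation of alkenes with sulfonylhydrazones and tin-mediated radical cyclisations onto ketone-derived N-aziridinylimines. The seven-membered ring (the bicyclo[4.1.1]octane that shares the cyclobutane) closes in the 7-exo-trig mode. C10 is the only new stereocenter and is fixed by the ring: C11 can bond only to the face of C10 that is 1,3-diaxial to the side chain on C4, so the hydrogen must end on the face of the three-carbon bridge. The step needs chemoselective hydrogen-atom transfer and cyclisation faster than radical reduction; the isopropenyl group is the only alkene left, the chain is held directly above C10, and addition relieves the strain of the sp2 carbon in the four-membered ring.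

Step 13
Reactants: 19 tricyclic bis-silyl ether with the C10–C11 bond
Product: 20 tricyclic C6 alcohol (C1 TBS ether, C3 isobutyrate)
Conditions: pyridinium p-toluenesulfonate (0.2 equiv), MeOH, 0 → 23 °C
Reagents that add atoms: none
Why: Acid-catalysed methanolysis should remove the triethylsilyl ether selectively because the TBS ether on the neopentyl-type C1 oxygen is far less labile.

Step 14
Reactants: 20 tricyclic C6 alcohol (C1 TBS ether, C3 isobutyrate)
Product: 22 tricyclic enone TBS ether, via saturated ketone 21 (not isolated)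
Conditions: IBX (4 equiv), DMSO, 25 → 75 °C
Reagents that add atoms: none
Why: IBX oxidation of the secondary alcohol followed by IBX dehydrogenation of the ketone, in which only C7 can enolise because C5 is a cyclobutane bridgehead, so the double bond should form at C7=C8 and the sacrificial C8 center is erased.

Step 15
Reactants: 22 tricyclic enone TBS ether
Product: 23 tricyclic C1 alcohol (enone, C3 isobutyrate)
Conditions: HF·pyridine, pyridine, THF, 0 → 40 °C
Reagents that add atoms: none
Why: Fluoride-mediated desilylation under buffered, weakly acidic conditions should free the C1 hydroxyl without 1,3-acyl migration of the isobutyrate.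

Step 16
Reactants: 23 tricyclic C1 alcohol (enone, C3 isobutyrate)
Product: 24 CNP0214356.1
Conditions: methacryloyl chloride, Et3N, 4-(dimethylamino)pyridine (0.1 equiv), CH2Cl2, 0 → 23 °C
Reagents that add atoms: methacryloyl chloride, C=C(C)C(Cl)=O
Why: Acylation of the hindered secondary alcohol with the acid chloride under nucleophilic catalysis should give the methacrylate without touching the enone or the isobutyrate.

Compound list
1 | (2E)-3-methyl-4-oxobut-2-en-1-yl acetate [(E)-4-acetoxy-2-methylbut-2-enal] | CC(=O)OC/C=C(\C)C=O | starting material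
2 | 3-methylbut-3-en-2-one | CC(=O)C(C)=C | starting material
3 | (2E,4R)-4-hydroxy-3,7-dimethyl-6-oxoocta-2,7-dien-1-yl acetate | CC(=O)OC/C=C(\C)[C@H](O)CC(=O)C(C)=C | intermediate
4 | (2E,4R,6R)-1-acetoxy-6-hydroxy-3,7-dimethylocta-2,7-dien-4-yl 2-methylpropanoate | CC(=O)OC/C=C(\C)[C@H](OC(=O)C(C)C)C[C@@H](O)C(C)=C | intermediate
5 | (2E,4R,6R)-1-acetoxy-6-[tert-butyl(dimethyl)silyl]oxy-3,7-dimethylocta-2,7-dien-4-yl 2-methylpropanoate | CC(=O)OC/C=C(\C)[C@H](OC(=O)C(C)C)C[C@@H](O[Si](C)(C)C(C)(C)C)C(C)=C | intermediate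
6 | (2E,4R,6R)-6-[tert-butyl(dimethyl)silyl]oxy-1-hydroxy-3,7-dimethylocta-2,7-dien-4-yl 2-methylpropanoate | OC/C=C(\C)[C@H](OC(=O)C(C)C)C[C@@H](O[Si](C)(C)C(C)(C)C)C(C)=C | intermediate
7 | (2E,4R,6R)-6-[tert-butyl(dimethyl)silyl]oxy-3,7-dimethyl-1-oxoocta-2,7-dien-4-yl 2-methylpropanoate | O=C/C=C(\C)[C@H](OC(=O)C(C)C)C[C@@H](O[Si](C)(C)C(C)(C)C)C(C)=C | intermediate
8 | methyl 3-methylbut-2-enoate | COC(=O)C=C(C)C | starting material
9 | tert-butyl[(1-methoxy-3-methylbuta-1,3-dien-1-yl)oxy]dimethylsilane | C=C(C)C=C(OC)O[Si](C)(C)C(C)(C)C | intermediate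
10 | methyl (2E,5S,6E,8R,10R)-10-[tert-butyl(dimethyl)silyl]oxy-5-hydroxy-3,7,11-trimethyl-8-(2-methylpropanoyloxy)dodeca-2,6,11-trienoate | COC(=O)/C=C(\C)C[C@H](O)/C=C(\C)[C@H](OC(=O)C(C)C)C[C@@H](O[Si](C)(C)C(C)(C)C)C(C)=C | intermediate
11 | methyl (2E,5S,6E,8R,10R)-10-[tert-butyl(dimethyl)silyl]oxy-3,7,11-trimethyl-8-(2-methylpropanoyloxy)-5-(triethylsilyloxy)dodeca-2,6,11-trienoate | COC(=O)/C=C(\C)C[C@H](O[Si](CC)(CC)CC)/C=C(\C)[C@H](OC(=O)C(C)C)C[C@@H](O[Si](C)(C)C(C)(C)C)C(C)=C | intermediate
12 | methyl (3R,5S,6E,8R,10R)-10-[tert-butyl(dimethyl)silyl]oxy-3,7,11-trimethyl-8-(2-methylpropanoyloxy)-5-(triethylsilyloxy)dodeca-6,11-dienoate | COC(=O)C[C@H](C)C[C@H](O[Si](CC)(CC)CC)/C=C(\C)[C@H](OC(=O)C(C)C)C[C@@H](O[Si](C)(C)C(C)(C)C)C(C)=C | intermediate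
13 | (3R,5S,6E,8R,10R)-10-[tert-butyl(dimethyl)silyl]oxy-3,7,11-trimethyl-8-(2-methylpropanoyloxy)-5-(triethylsilyloxy)dodeca-6,11-dienoic acid | OC(=O)C[C@H](C)C[C@H](O[Si](CC)(CC)CC)/C=C(\C)[C@H](OC(=O)C(C)C)C[C@@H](O[Si](C)(C)C(C)(C)C)C(C)=C | intermediate
14 | acid chloride of 13 | ClC(=O)C[C@H](C)C[C@H](O[Si](CC)(CC)CC)/C=C(\C)[C@H](OC(=O)C(C)C)C[C@@H](O[Si](C)(C)C(C)(C)C)C(C)=C | intermediate (not isolated)
15 | alkylketene derived from 14 (C10=C9 ketene) | O=C=C[C@H](C)C[C@H](O[Si](CC)(CC)CC)/C=C(\C)[C@H](OC(=O)C(C)C)C[C@@H](O[Si](C)(C)C(C)(C)C)C(C)=C | intermediate (not isolated)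
16 | bicyclo[3.1.1]heptan-6-one (C10 ketone); C4 bears methyl syn to the C6–C8 bridge and, anti to it, the chain CH(OCOiPr)–CH2–CH(OTBS)–C(CH3)=CH2 (C3 R, C1 R); C6 (S)-OSiEt3 and C8 (R)-CH3 on the ketone side; C4 R, C5 R, C9 R | C=C(C)[C@H](O[Si](C)(C)C(C)(C)C)C[C@@H](OC(=O)C(C)C)[C@@]1(C)[C@@H]2[C@@H](O[Si](CC)(CC)CC)C[C@@H](C)[C@H]1C2=O | intermediate
17 | N-tosylhydrazone of ketone 16 at C10 | C=C(C)[C@H](O[Si](C)(C)C(C)(C)C)C[C@@H](OC(=O)C(C)C)[C@@]1(C)[C@@H]2[C@@H](O[Si](CC)(CC)CC)C[C@@H](C)[C@H]1C2=NNS(=O)(=O)c1ccc(C)cc1 | intermediate (not isolated)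
18 | tricyclic N'-tosylhydrazide: C10 bonded to C11 and to NH–NHTs (nitrogen on the face of the three-carbon bridge) | CC(C)(C)[Si](C)(C)O[C@@H]1C[C@@H](OC(=O)C(C)C)[C@@]2(C)[C@@H]3[C@@H](O[Si](CC)(CC)CC)C[C@@H](C)[C@H]2[C@]3(NNS(=O)(=O)c2ccc(C)cc2)C1(C)C | intermediate (not isolated)
19 | tricyclic bis-silyl ether: skeleton of the target with C1 OTBS, C3 isobutyrate, C6 (S)-OSiEt3, C7 methylene, C8 (R)-CH3; C1, C3, C4, C5, C10 configured as in the target | CC(C)(C)[Si](C)(C)O[C@@H]1C[C@@H](OC(=O)C(C)C)[C@@]2(C)[C@@H]3[C@@H](O[Si](CC)(CC)CC)C[C@@H](C)[C@H]2[C@@H]3C1(C)C | intermediate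
20 | tricyclic C6 alcohol: as 19 with C6 (S)-OH | CC(C)(C)[Si](C)(C)O[C@@H]1C[C@@H](OC(=O)C(C)C)[C@@]2(C)[C@@H]3[C@@H](O)C[C@@H](C)[C@H]2[C@@H]3C1(C)C | intermediate
21 | tricyclic saturated C6 ketone: as 20 with C6=O, C8 (R)-CH3 | CC(C)(C)[Si](C)(C)O[C@@H]1C[C@@H](OC(=O)C(C)C)[C@@]2(C)[C@@H]3C(=O)C[C@@H](C)[C@H]2[C@@H]3C1(C)C | intermediate (not isolated)
22 | tricyclic enone TBS ether: target skeleton with C6=O, C7=C8, C1 OTBS, C3 isobutyrate | CC(C)(C)[Si](C)(C)O[C@@H]1C[C@@H](OC(=O)C(C)C)[C@@]2(C)[C@@H]3C(=O)C=C(C)[C@H]2[C@@H]3C1(C)C | intermediate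
23 | tricyclic C1 alcohol: as 22 with C1 (R)-OH | O[C@@H]1C[C@@H](OC(=O)C(C)C)[C@@]2(C)[C@@H]3C(=O)C=C(C)[C@H]2[C@@H]3C1(C)C | intermediate
24 | CNP0214356.1 (C1 R methacrylate, C3 R isobutyrate, C4 R, C5 R, C9 R, C10 S) | C=C(C)C(=O)O[C@@H]1C[C@@H](OC(=O)C(C)C)[C@@]2(C)[C@@H]3C(=O)C=C(C)[C@H]2[C@@H]3C1(C)C | target

Total step count: 16. Longest linear sequence: 15 steps (steps 1–5 and 7–16; step 6 prepares the dienol ether 9 on a side branch).

Steps most likely to fail

Step 12 (key step). What may go wrong: the tertiary radical is reduced, so the isopropenyl group is simply hydrogenated, faster than it closes the seven-membered ring onto the hindered C=N. Fallback with a tin-hydride chain and an acceptor that fragments irreversibly: starting from ketone 16, Markovnikov hydrochlorination of the isopropenyl group (Co(BF4)2·6H2O with a salicylaldimine ligand, TsCl, PhSiH3, EtOH) would give the tertiary chloride F1. Condensation of F1 with 1-amino-2-phenylaziridine would give the N-aziridinylimine F2. Bu3SnH with azobisisobutyronitrile in refluxing benzene (slow addition) would abstract chlorine, cyclise the C11 radical onto C10, and expel styrene and N2; the resulting C10 radical is reduced by the stannane to tricycle 19, where the route is rejoined.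

Step 11. What may go wrong: the alkylketene dimerises or oligomerises before it is intercepted by the trisubstituted alkene, which the allylic silyl ether deactivates, or the two alkene faces are not well differentiated. Fallback with a keteniminium ion in place of the ketene: starting from acid 13, coupling with pyrrolidine (EDC·HCl, HOBt, CH2Cl2) would give the pyrrolidine amide F3. Tf2O and 2,4,6-collidine in refluxing 1,2-dichloroethane would generate the more electrophilic keteniminium ion, whose intramolecular [2+2] cycloaddition under the same A(1,3) control gives the cyclobutaniminium triflate F4. Hydrolysis of F4 with aqueous NaHCO3 returns to ketone 16.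

Step 14. What may go wrong: the dehydrogenation stalls at the saturated ketone, or over-oxidation sets in at the temperature it needs. Fallback in separate, milder operations: starting from alcohol 20, Dess–Martin periodinane would give ketone 21, isolated in this variant. TMSOTf and Et3N would give the trimethylsilyl enol ether F5, which can only form toward C7. Pd(OAc)2 in MeCN (Saegusa–Ito oxidation) would then give enone 22, where the route is rejoined.

Further compounds
F1 | step 12 | tertiary chloride: ketone 16 with the isopropenyl group converted into C(CH3)2Cl | CC(C)(Cl)[C@H](O[Si](C)(C)C(C)(C)C)C[C@@H](OC(=O)C(C)C)[C@@]1(C)[C@@H]2[C@@H](O[Si](CC)(CC)CC)C[C@@H](C)[C@H]1C2=O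
F2 | step 12 | N-(2-phenylaziridin-1-yl)imine of F1 at C10 | CC(C)(Cl)[C@H](O[Si](C)(C)C(C)(C)C)C[C@@H](OC(=O)C(C)C)[C@@]1(C)[C@@H]2[C@@H](O[Si](CC)(CC)CC)C[C@@H](C)[C@H]1C2=NN3CC3c3ccccc3
F3 | step 11 | pyrrolidine amide of acid 13 | O=C(N1CCCC1)C[C@H](C)C[C@H](O[Si](CC)(CC)CC)/C=C(\C)[C@H](OC(=O)C(C)C)C[C@@H](O[Si](C)(C)C(C)(C)C)C(C)=C
F4 | step 11 | cyclobutaniminium triflate: 16 with C10=N+(pyrrolidine) in place of C10=O | C=C(C)[C@H](O[Si](C)(C)C(C)(C)C)C[C@@H](OC(=O)C(C)C)[C@@]1(C)[C@@H]2[C@@H](O[Si](CC)(CC)CC)C[C@@H](C)[C@H]1C2=[N+]3CCCC3.[O-]S(=O)(=O)C(F)(F)F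
F5 | step 14 | trimethylsilyl enol ether of ketone 21 (C6–OSiMe3, C6=C7) | CC(C)(C)[Si](C)(C)O[C@@H]1C[C@@H](OC(=O)C(C)C)[C@@]2(C)[C@@H]3C(O[Si](C)(C)C)=C[C@@H](C)[C@H]2[C@@H]3C1(C)C
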